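All constants are assumed; the result is computed.

Do not read 80.0% of D reacted as that much turned over: D.Q counts as reacted and has made no J.

    E ⇌ Q, rate k1*(cs1 - [Q]) while solid is left; crystals form when [Q] > cs1 (cs1 = 3.7 mM, k1 = 9.49 min⁻¹)
    D + Q ⇌ D.Q, settled at all times (K2 = 98.2 M⁻¹)
    G + J ⇌ G.J, settled at all times (K3 = 4330 M⁻¹)
    D + G → J + Q (k4 = 5.11 M⁻¹ min⁻¹)

D 20 mM; time 10 min

* the concentration of G at which the part of the D that has reacted at 10 min is just 80%, in mM

- in percentages every species weighs as the D in it: one D.Q counts as two
- for Q the E and D.Q are counted in
- as a solid, counted per litre of solution: E
- the amount of G is what is sought; it is there from the start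
- in an amount of Q, one D.Q counts as one Q
- what has gone from D into another species counts as reacted, even if it can come back
- run time (flask): 10 min

Work this flask in fractions of the D charge, at its target. Free D stands at 20.0%. Take Q at its solubility, 3.7 mM, so each free D carries 0.363 D.Q. The turnover needed is then 72.7%.

Each turnover spends one G and makes one J. With free G at one D charge, 98.9% of that J sits as G.J. Call the free G lost per D turned over the G toll: 1.99.

Now hold G steady, which makes the step pseudo-first-order in D. Free D is the unturned D divided by 1.36. The turnover needs a log clock of 1.30, and that takes a mean free G of 34.7 mM, or 1.73 charges. Add the toll on the midpoint, half the turnover. The charge comes to 49.1 mM.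

The weak link is that midpoint. On the log clock the mean turnover is 44.0%, not 36.4%. Reforged, the charge is 52.2 mM.

The forecast gives 53 mM, on the ground that “free G falls by about two per turnover”. My figure lies lower.

The simulation gives 52.9 mM, so the forecast holds. In this flask the D + G step did half of its turnover up to 10 min by 2.34 min, while the falling out of Q as crystals reached that mark by 5.03 min. The toll on the reckoned turnover of 72.7% leaves 45.3% of the charged G free, and the flask reads 45.4% at 10.0 min. A second flask, with a quarter more G, reached 86.3% reacted; with Q taken at its solubility, that reckons to a turnover of 81.4%. Toll and log clock ask 65.4 mM for that turnover, and that flask held 66.1 mM.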